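**Retrosynthetic overview**

1. The last step closes the ten-membered carbocycle (ring A) at C6–C7 by a chiral-acid-catalysed allylboration of a (Z)-enal with a tethered (E)-2-(methoxycarbonyl)allylboronate; the resulting O-boryl alkoxide then closes the α-methylene lactone (ring B). Ring order: oxolane hemiketal (ring C), then ring A, then ring B.
2. The (Z)-4-oxo-enal (C3–C6) and ring C come from singlet-oxygen opening of a 2-alkyl-3-methylfuran with a γ-hydroxyl; the furan fixes the 4Z geometry.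
3. The allylboronate comes from SN2' borylation of a Morita–Baylis–Hillman carbonate, made from an α-acyloxy aldehyde (C7) that is unmasked by cleaving a styryl group.
4. C8 is set by oxazaborolidine-catalysed enone reduction; C10 (first stereocentre) by an amine-catalysed aldol of benzalacetone with a furyl α-keto ester built from 3-methylfurfural.
5. The (R)-2-methylbutanoyl group comes from asymmetric hydrogenation of tiglic acid.

Assumption: the SMILES is taken literally (cis-fused 6,12-lactone; 3S,6S,7R,8R,10R,2'R; atom labels C1–C15 follow germacrane numbering), and the catalyst antipodes named are those expected by analogy to give these configurations; the route has not been tested experimentally.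

**Step 1**
Reactants: 1 3-methylfuran-2-carbaldehyde; 2 ethyl 2-oxo-3-(triphenyl-λ5-phosphanylidene)propanoate
Product: 4 ethyl 4-(3-methylfuran-2-yl)-2-oxobutanoate, via enone ester 3 (not isolated)
Conditions: EtOAc, 70 °C; then 5% Pd/C, H2 (1 atm), 0 °C → rt, stopped after 1 equiv H2
Reagents that add atoms: none
Why: Wittig olefination with an acyl-stabilised ylide gives the E enone, whose doubly activated C=C is hydrogenated far faster than the furan or the keto ester on palladium.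

**Step 2**
Reactants: 4 ethyl 4-(3-methylfuran-2-yl)-2-oxobutanoate; 5 (3E)-4-phenylbut-3-en-2-one
Product: 6 ethyl (2R,5E)-2-hydroxy-2-[2-(3-methylfuran-2-yl)ethyl]-4-oxo-6-phenylhex-5-enoate
Conditions: 9-amino-9-deoxy-epi-quinidine (20 mol%), CF3CO2H (40 mol%), 5 (4 equiv), PhMe, 0 °C
Reagents that add atoms: none
Why: Primary-amine (enamine) catalysed cross-aldol: the only enolisable site of 5 is its methyl group, and the protonated quinuclidine hydrogen-bonds the α-keto ester so that one face of the ketone is attacked, setting the quaternary carbinol C10 (2R) as the first stereocentre.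

**Step 3**
Reactants: 6 ethyl (2R,5E)-2-hydroxy-2-[2-(3-methylfuran-2-yl)ethyl]-4-oxo-6-phenylhex-5-enoate
Product: 8 (2R,4R,5E)-2-[2-(3-methylfuran-2-yl)ethyl]-6-phenylhex-5-ene-1,2,4-triol, via diol ester 7 (not isolated)
Conditions: (S)-2-methyl-CBS-oxazaborolidine (20 mol%), BH3·SMe2 (2.5 equiv), THF, −30 °C; then LiBH4, MeOH, 0 °C → rt
Reagents that add atoms: none
Why: Corey–Bakshi–Shibata reduction treats the styryl group as the large substituent and delivers hydride under catalyst control to give the 4R allylic alcohol (C8), after which LiBH4 reduces the α-hydroxy ester (or its γ-lactone) to the primary alcohol C14.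

**Step 4**
Reactants: 8 (2R,4R,5E)-2-[2-(3-methylfuran-2-yl)ethyl]-6-phenylhex-5-ene-1,2,4-triol
Product: 9 (2R,3E)-1-{(4R)-2,2-dimethyl-4-[2-(3-methylfuran-2-yl)ethyl]-1,3-dioxolan-4-yl}-4-phenylbut-3-en-2-ol
Conditions: Me2C(OMe)2, PPTS (cat.), acetone, rt
Reagents that add atoms: 2,2-dimethoxypropane, COC(C)(C)OC
Why: Thermodynamic acetonide formation takes the primary/tertiary 1,2-diol as the five-membered dioxolane, because the alternative 1,3-dioxane would need an axial group on the quaternary carbon; only the C8 hydroxyl stays free.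

**Step 5**
Reactants: 10 tiglic acid, (2E)-2-methylbut-2-enoic acid
Product: 11 (2R)-2-methylbutanoic acid
Conditions: H2 (4 atm), Ru(OAc)2[(R)-H8-BINAP] (0.5 mol%), MeOH, rt
Reagents that add atoms: none
Why: Carboxylate-directed asymmetric hydrogenation of an α,β-unsaturated acid on the ruthenium bisphosphine catalyst sets the side-chain stereocentre, the R ligand giving the R acid.

**Step 6**
Reactants: 9 (2R,3E)-1-{(4R)-2,2-dimethyl-4-[2-(3-methylfuran-2-yl)ethyl]-1,3-dioxolan-4-yl}-4-phenylbut-3-en-2-ol; 11 (2R)-2-methylbutanoic acid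
Product: 12 (2R,3E)-1-{(4R)-2,2-dimethyl-4-[2-(3-methylfuran-2-yl)ethyl]-1,3-dioxolan-4-yl}-4-phenylbut-3-en-2-yl (2R)-2-methylbutanoate
Conditions: DIC, DMAP (cat.), CH2Cl2, 0 °C → rt
Reagents that add atoms: none
Why: Steglich esterification acylates the only free hydroxyl (C8) under neutral conditions that leave the acetonide and furan alone and do not touch either stereocentre.

**Step 7**
Reactants: 12 (2R,3E)-1-{(4R)-2,2-dimethyl-4-[2-(3-methylfuran-2-yl)ethyl]-1,3-dioxolan-4-yl}-4-phenylbut-3-en-2-yl (2R)-2-methylbutanoate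
Product: 13 (2R)-1-{(4R)-2,2-dimethyl-4-[2-(3-methylfuran-2-yl)ethyl]-1,3-dioxolan-4-yl}-3-oxopropan-2-yl (2R)-2-methylbutanoate
Conditions: OsO4 (2 mol%), NaIO4 (4 equiv), 2,6-lutidine, dioxane/H2O (3:1), rt
Reagents that add atoms: osmium tetroxide, O=[Os](=O)(=O)=O (catalytic oxygen transfer); sodium periodate, [Na+].[O-]I(=O)(=O)=O (terminal oxygen source)
Why: Lemieux–Johnson cleavage of the styryl alkene unmasks the C7 aldehyde under buffered, non-acidic conditions that keep the acetonide, and the styrene-type alkene is osmylated much faster than the furan.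

**Step 8**
Reactants: 13 (2R)-1-{(4R)-2,2-dimethyl-4-[2-(3-methylfuran-2-yl)ethyl]-1,3-dioxolan-4-yl}-3-oxopropan-2-yl (2R)-2-methylbutanoate; 14 methyl acrylate
Product: 15 methyl (4R)-5-{(4R)-2,2-dimethyl-4-[2-(3-methylfuran-2-yl)ethyl]-1,3-dioxolan-4-yl}-3-hydroxy-2-methylidene-4-{[(2R)-2-methylbutanoyl]oxy}pentanoate (both C3 epimers)
Conditions: DABCO (1 equiv), 14 (10 equiv), MeOH (cat.), rt
Reagents that add atoms: none
Why: Morita–Baylis–Hillman reaction joins C7 to the acrylate α-carbon (C11); the α-acyloxy aldehyde is an activated acceptor, and the new carbinol configuration is irrelevant because C7 becomes sp2 in step 10.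

**Step 9**
Reactants: 15 methyl (4R)-5-{(4R)-2,2-dimethyl-4-[2-(3-methylfuran-2-yl)ethyl]-1,3-dioxolan-4-yl}-3-hydroxy-2-methylidene-4-{[(2R)-2-methylbutanoyl]oxy}pentanoate
Product: 16 methyl (4R)-3-[(tert-butoxycarbonyl)oxy]-5-{(4R)-2,2-dimethyl-4-[2-(3-methylfuran-2-yl)ethyl]-1,3-dioxolan-4-yl}-2-methylidene-4-{[(2R)-2-methylbutanoyl]oxy}pentanoate
Conditions: Boc2O, DMAP (10 mol%), CH2Cl2, 0 °C
Reagents that add atoms: di-tert-butyl dicarbonate, CC(C)(C)OC(=O)OC(=O)OC(C)(C)C
Why: DMAP-catalysed carbonate formation converts the allylic hydroxyl at once into a leaving group, which also stops any 1,2-shift of the neighbouring ester.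

**Step 10**
Reactants: 16 methyl (4R)-3-[(tert-butoxycarbonyl)oxy]-5-{(4R)-2,2-dimethyl-4-[2-(3-methylfuran-2-yl)ethyl]-1,3-dioxolan-4-yl}-2-methylidene-4-{[(2R)-2-methylbutanoyl]oxy}pentanoate
Product: 17 methyl (2E,4R)-5-{(4R)-2,2-dimethyl-4-[2-(3-methylfuran-2-yl)ethyl]-1,3-dioxolan-4-yl}-4-{[(2R)-2-methylbutanoyl]oxy}-2-[(4,4,5,5-tetramethyl-1,3,2-dioxaborolan-2-yl)methyl]pent-2-enoate
Conditions: B2pin2 (1.2 equiv), CuCl (5 mol%), Xantphos (5 mol%), KOtBu (10 mol%), THF, 0 °C → rt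
Reagents that add atoms: bis(pinacolato)diboron, CC1(C)OB(OC1(C)C)B1OC(C)(C)C(C)(C)O1
Why: Copper-catalysed SN2' allylic borylation (boryl-cupration of the acrylate terminus, then β-elimination of carbonate) gives the trisubstituted alkene with C8 trans to the ester and cis to CH2B, the geometry that leads to a cis lactone.

**Step 11**
Reactants: 17 methyl (2E,4R)-5-{(4R)-2,2-dimethyl-4-[2-(3-methylfuran-2-yl)ethyl]-1,3-dioxolan-4-yl}-4-{[(2R)-2-methylbutanoyl]oxy}-2-[(4,4,5,5-tetramethyl-1,3,2-dioxaborolan-2-yl)methyl]pent-2-enoate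
Product: 18 methyl (2E,4R,6R)-6-hydroxy-6-(hydroxymethyl)-8-(3-methylfuran-2-yl)-4-{[(2R)-2-methylbutanoyl]oxy}-2-[(4,4,5,5-tetramethyl-1,3,2-dioxaborolan-2-yl)methyl]oct-2-enoate
Conditions: PPTS, MeOH, 40 °C
Reagents that add atoms: none
Why: Mild acid-catalysed transketalisation removes the acetonide, while the ester-deactivated pinacol allylboronate and the dialkylfuran are stable to PPTS in methanol.

**Step 12**
Reactants: 18 methyl (2E,4R,6R)-6-hydroxy-6-(hydroxymethyl)-8-(3-methylfuran-2-yl)-4-{[(2R)-2-methylbutanoyl]oxy}-2-[(4,4,5,5-tetramethyl-1,3,2-dioxaborolan-2-yl)methyl]oct-2-enoate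
Product: 21 methyl (2E,4R)-5-[(2R)-7-hydroxy-2-(hydroxymethyl)-9-methyl-1,6-dioxaspiro[4.4]non-8-en-2-yl]-4-{[(2R)-2-methylbutanoyl]oxy}-2-[(4,4,5,5-tetramethyl-1,3,2-dioxaborolan-2-yl)methyl]pent-2-enoate (spiro and lactol epimers), via furan endoperoxide 19 (not isolated), via open Z keto enal 20 (not isolated)
Conditions: O2, methylene blue (cat.), hν (visible), CH2Cl2, −78 °C; then Me2S, −78 °C → rt
Reagents that add atoms: dioxygen, O=O
Why: Singlet-oxygen [4+2] cycloaddition to the electron-rich furan and sulfide reduction give the (Z)-4-oxo-enal, with the Z geometry inherited from the ring; the γ-hydroxyl (O10) captures the C3 ketone as the oxolane hemiketal (ring C), which closes further to the spiro-lactol, protecting both the Z alkene and the ketone.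

**Step 13**
Reactants: 21 methyl (2E,4R)-5-[(2R)-7-hydroxy-2-(hydroxymethyl)-9-methyl-1,6-dioxaspiro[4.4]non-8-en-2-yl]-4-{[(2R)-2-methylbutanoyl]oxy}-2-[(4,4,5,5-tetramethyl-1,3,2-dioxaborolan-2-yl)methyl]pent-2-enoate
Product: 24 (3S,6S,7R,8R,10R)-3,14-dihydroxy-8-{[(2R)-2-methylbutanoyl]oxy}-3,10-epoxygermacra-4Z,11(13)-dien-6,12-olide (the target), via open hemiketal enal 22 (not isolated), via macrocyclic boryl ether 23 (not isolated)
Conditions: (R)-3,3'-bis(2,4,6-triisopropylphenyl)-1,1'-binaphthyl-2,2'-diyl hydrogen phosphate [(R)-TRIP] (20 mol%), PhMe (1 mM), 4 Å MS, 40 °C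
Reagents that add atoms: none
Why: Proposed new method: a chiral-phosphoric-acid-catalysed macrocyclising allylboration–lactonisation, in which the acid opens the lactol to the hemiketal enal 22 (ketone still masked, the two arms held cis on the oxolane) and activates the boronate for a closed chair transition state where C8 (cis to CH2B) sits axial so that C6–O and C7–C8 come out syn (cis lactone), the R acid directs attack on the re face of the aldehyde (6S, hence 7R), which matches the A(1,3)-preferred allyl face (H8 in plane, attack anti to the C8–C9 bond), the O-boryl alkoxide then lactonises onto the methyl ester and C3 settles as the only hemiketal epimer the bridge allows; the closest known reactions are the phosphoric-acid-catalysed intermolecular allylboration of aldehydes with pinacol allylboronates, the Brønsted-acid-promoted addition of 2-alkoxycarbonylallylboronates to aldehydes that gives α-methylene-γ-butyrolactones, and metal-mediated macrocyclic Barbier allylations of germacranolide precursors.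

**Compound list**

1 | 3-methylfuran-2-carbaldehyde | Cc1ccoc1C=O | starting material
2 | ethyl 2-oxo-3-(triphenyl-λ5-phosphanylidene)propanoate | CCOC(=O)C(=O)C=P(c1ccccc1)(c1ccccc1)c1ccccc1 | starting material
3 | ethyl (3E)-4-(3-methylfuran-2-yl)-2-oxobut-3-enoate (transient enone ester) | Cc1ccoc1/C=C/C(=O)C(=O)OCC | intermediate
4 | ethyl 4-(3-methylfuran-2-yl)-2-oxobutanoate | Cc1ccoc1CCC(=O)C(=O)OCC | intermediate
5 | (3E)-4-phenylbut-3-en-2-one | CC(=O)/C=C/c1ccccc1 | starting material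
6 | ethyl (2R,5E)-2-hydroxy-2-[2-(3-methylfuran-2-yl)ethyl]-4-oxo-6-phenylhex-5-enoate | Cc1ccoc1CC[C@](C(=O)OCC)(CC(=O)/C=C/c1ccccc1)O | intermediate
7 | ethyl (2R,4R,5E)-2,4-dihydroxy-2-[2-(3-methylfuran-2-yl)ethyl]-6-phenylhex-5-enoate (transient diol ester) | Cc1ccoc1CC[C@](C(=O)OCC)(C[C@@H](O)/C=C/c1ccccc1)O | intermediate
8 | (2R,4R,5E)-2-[2-(3-methylfuran-2-yl)ethyl]-6-phenylhex-5-ene-1,2,4-triol | Cc1ccoc1CC[C@](CO)(C[C@@H](O)/C=C/c1ccccc1)O | intermediate
9 | (2R,3E)-1-{(4R)-2,2-dimethyl-4-[2-(3-methylfuran-2-yl)ethyl]-1,3-dioxolan-4-yl}-4-phenylbut-3-en-2-ol | Cc1ccoc1CC[C@]2(COC(C)(C)O2)C[C@@H](O)/C=C/c1ccccc1 | intermediate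
10 | tiglic acid, (2E)-2-methylbut-2-enoic acid | C/C=C(\C)C(=O)O | starting material
11 | (2R)-2-methylbutanoic acid | CC[C@@H](C)C(=O)O | intermediate
12 | (2R,3E)-1-{(4R)-2,2-dimethyl-4-[2-(3-methylfuran-2-yl)ethyl]-1,3-dioxolan-4-yl}-4-phenylbut-3-en-2-yl (2R)-2-methylbutanoate | Cc1ccoc1CC[C@]2(COC(C)(C)O2)C[C@@H](OC(=O)[C@H](C)CC)/C=C/c1ccccc1 | intermediate
13 | (2R)-1-{(4R)-2,2-dimethyl-4-[2-(3-methylfuran-2-yl)ethyl]-1,3-dioxolan-4-yl}-3-oxopropan-2-yl (2R)-2-methylbutanoate | Cc1ccoc1CC[C@]2(COC(C)(C)O2)C[C@@H](OC(=O)[C@H](C)CC)C=O | intermediate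
14 | methyl acrylate | C=CC(=O)OC | starting material
15 | methyl (4R)-5-{(4R)-2,2-dimethyl-4-[2-(3-methylfuran-2-yl)ethyl]-1,3-dioxolan-4-yl}-3-hydroxy-2-methylidene-4-{[(2R)-2-methylbutanoyl]oxy}pentanoate (C3 epimers) | Cc1ccoc1CC[C@]2(COC(C)(C)O2)C[C@@H](OC(=O)[C@H](C)CC)C(O)C(=C)C(=O)OC | intermediate
16 | methyl (4R)-3-[(tert-butoxycarbonyl)oxy]-5-{(4R)-2,2-dimethyl-4-[2-(3-methylfuran-2-yl)ethyl]-1,3-dioxolan-4-yl}-2-methylidene-4-{[(2R)-2-methylbutanoyl]oxy}pentanoate (C3 epimers) | Cc1ccoc1CC[C@]2(COC(C)(C)O2)C[C@@H](OC(=O)[C@H](C)CC)C(OC(=O)OC(C)(C)C)C(=C)C(=O)OC | intermediate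
17 | methyl (2E,4R)-5-{(4R)-2,2-dimethyl-4-[2-(3-methylfuran-2-yl)ethyl]-1,3-dioxolan-4-yl}-4-{[(2R)-2-methylbutanoyl]oxy}-2-[(4,4,5,5-tetramethyl-1,3,2-dioxaborolan-2-yl)methyl]pent-2-enoate | Cc1ccoc1CC[C@]2(COC(C)(C)O2)C[C@@H](OC(=O)[C@H](C)CC)/C=C(\CB3OC(C)(C)C(C)(C)O3)C(=O)OC | intermediate
18 | methyl (2E,4R,6R)-6-hydroxy-6-(hydroxymethyl)-8-(3-methylfuran-2-yl)-4-{[(2R)-2-methylbutanoyl]oxy}-2-[(4,4,5,5-tetramethyl-1,3,2-dioxaborolan-2-yl)methyl]oct-2-enoate | Cc1ccoc1CC[C@](CO)(C[C@@H](OC(=O)[C@H](C)CC)/C=C(\CB2OC(C)(C)C(C)(C)O2)C(=O)OC)O | intermediate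
19 | furan endoperoxide of 18: the 6-methyl-2,3,7-trioxabicyclo[2.2.1]hept-5-en-1-yl derivative (transient) | CC1=CC2OOC1(CC[C@](CO)(C[C@@H](OC(=O)[C@H](C)CC)/C=C(\CB3OC(C)(C)C(C)(C)O3)C(=O)OC)O)O2 | intermediate
20 | methyl (2E,4R,6R,10Z)-6-hydroxy-6-(hydroxymethyl)-10-methyl-4-{[(2R)-2-methylbutanoyl]oxy}-9,12-dioxo-2-[(4,4,5,5-tetramethyl-1,3,2-dioxaborolan-2-yl)methyl]dodeca-2,10-dienoate (transient open keto enal) | O=C/C=C(/C)C(=O)CC[C@](CO)(C[C@@H](OC(=O)[C@H](C)CC)/C=C(\CB1OC(C)(C)C(C)(C)O1)C(=O)OC)O | intermediate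
21 | methyl (2E,4R)-5-[(2R)-7-hydroxy-2-(hydroxymethyl)-9-methyl-1,6-dioxaspiro[4.4]non-8-en-2-yl]-4-{[(2R)-2-methylbutanoyl]oxy}-2-[(4,4,5,5-tetramethyl-1,3,2-dioxaborolan-2-yl)methyl]pent-2-enoate (spiro and lactol epimers) | CC1=CC(O)OC12CC[C@](CO)(C[C@@H](OC(=O)[C@H](C)CC)/C=C(\CB3OC(C)(C)C(C)(C)O3)C(=O)OC)O2 | intermediate
22 | methyl (2E,4R)-5-{(2R)-5-hydroxy-2-(hydroxymethyl)-5-[(2Z)-4-oxobut-2-en-2-yl]oxolan-2-yl}-4-{[(2R)-2-methylbutanoyl]oxy}-2-[(4,4,5,5-tetramethyl-1,3,2-dioxaborolan-2-yl)methyl]pent-2-enoate (transient ring-opened tautomer of 21) | O=C/C=C(/C)C1(O)CC[C@](CO)(C[C@@H](OC(=O)[C@H](C)CC)/C=C(\CB2OC(C)(C)C(C)(C)O2)C(=O)OC)O1 | intermediate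
23 | methyl 2-[(3S,6S,7S,8R,10R)-3-hydroxy-10-(hydroxymethyl)-4-methyl-8-{[(2R)-2-methylbutanoyl]oxy}-6-[(4,4,5,5-tetramethyl-1,3,2-dioxaborolan-2-yl)oxy]-3,10-epoxycyclodec-4Z-en-7-yl]prop-2-enoate, germacrane numbering (transient macrocyclic boryl ether) | COC(=O)C(=C)[C@H]1[C@@H](OB2OC(C)(C)C(C)(C)O2)/C=C(/C)[C@]3(O)CC[C@](CO)(C[C@H]1OC(=O)[C@H](C)CC)O3 | intermediate
24 | (3S,6S,7R,8R,10R)-3,14-dihydroxy-8-{[(2R)-2-methylbutanoyl]oxy}-3,10-epoxygermacra-4Z,11(13)-dien-6,12-olide, CNP0328225.2 | C=C1C(=O)O[C@H]2/C=C(/C)[C@]3(O)CC[C@](CO)(C[C@@H](OC(=O)[C@H](C)CC)[C@@H]12)O3 | target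

**Step count and risks**

Total step count: 13. Longest linear sequence: 12 steps (steps 1–4 and 6–13, from 1 to 24); step 5 is a one-step branch.

The three steps most likely to fail:

Step 13 (the proposed new macrocyclisation). The ester-deactivated boronate may be too sluggish under phosphoric-acid catalysis. The lactol may instead ionise and be C-allylated at C6. The catalyst may not override the substrate's facial bias, giving a C6/C7 diastereomer. The fallback uses known Barbier chemistry and sets out from 15. Mesylation and bromide exchange with allylic transposition (MsCl, Et3N; then LiBr, acetone) give methyl (2Z,4R)-2-(bromomethyl)-5-{(4R)-2,2-dimethyl-4-[2-(3-methylfuran-2-yl)ethyl]-1,3-dioxolan-4-yl}-4-{[(2R)-2-methylbutanoyl]oxy}pent-2-enoate F1. PPTS in methanol frees the diol to give methyl (2Z,4R,6R)-2-(bromomethyl)-6-hydroxy-6-(hydroxymethyl)-8-(3-methylfuran-2-yl)-4-{[(2R)-2-methylbutanoyl]oxy}oct-2-enoate F2. Photo-oxygenation and Me2S reduction as in step 12 give methyl (2Z,4R)-2-(bromomethyl)-5-[(2R)-7-hydroxy-2-(hydroxymethyl)-9-methyl-1,6-dioxaspiro[4.4]non-8-en-2-yl]-4-{[(2R)-2-methylbutanoyl]oxy}pent-2-enoate F3. Indium powder in THF/H2O at 1 mM then effects an intramolecular Barbier allylation, which is syn-selective for such (Z)-bromides, and lactonisation. This comes back to the route at 24; diastereomers would be separated by chromatography.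

Step 2 (the aldol that sets the first stereocentre). Keto ester 4 is enolisable and may self-condense, and an enone donor with this acceptor may give modest ee. The fallback sets out from 4 and 5. Compound 5 is silylated (TMSOTf, Et3N) to trimethyl{[(3E)-4-phenylbuta-1,3-dien-2-yl]oxy}silane F4. A Mukaiyama aldol with 4 under Cu(OTf)2 and a tert-butyl bis(oxazoline) ligand of the appropriate antipode (10 mol%, CH2Cl2, −78 °C) gives ethyl (2R,5E)-2-[2-(3-methylfuran-2-yl)ethyl]-4-oxo-6-phenyl-2-[(trimethylsilyl)oxy]hex-5-enoate F5. Dilute HCl in THF removes the silyl group, and the fallback comes back to the route at 6.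

Step 8 (Morita–Baylis–Hillman reaction of the α-acyloxy aldehyde). Days of exposure to the amine may epimerise C8 or move the 2-methylbutanoyl group onto the new hydroxyl. The fallback sets out from 13. It replaces the amine-catalysed reaction by a fast, non-basic vinylmetal addition with methyl 2-[bis(2-methylpropyl)alumanyl]prop-2-enoate F6, made in the flask from methyl propiolate, iBu2AlH and N-methylmorpholine N-oxide in THF at 0 °C. Addition to 13 at −20 °C and a mild acidic work-up bring the fallback back to the route at 15.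

**Further compounds**

F1 | step 13 | methyl (2Z,4R)-2-(bromomethyl)-5-{(4R)-2,2-dimethyl-4-[2-(3-methylfuran-2-yl)ethyl]-1,3-dioxolan-4-yl}-4-{[(2R)-2-methylbutanoyl]oxy}pent-2-enoate | Cc1ccoc1CC[C@]2(COC(C)(C)O2)C[C@@H](OC(=O)[C@H](C)CC)/C=C(\CBr)C(=O)OC
F2 | step 13 | methyl (2Z,4R,6R)-2-(bromomethyl)-6-hydroxy-6-(hydroxymethyl)-8-(3-methylfuran-2-yl)-4-{[(2R)-2-methylbutanoyl]oxy}oct-2-enoate | Cc1ccoc1CC[C@](CO)(C[C@@H](OC(=O)[C@H](C)CC)/C=C(\CBr)C(=O)OC)O
F3 | step 13 | methyl (2Z,4R)-2-(bromomethyl)-5-[(2R)-7-hydroxy-2-(hydroxymethyl)-9-methyl-1,6-dioxaspiro[4.4]non-8-en-2-yl]-4-{[(2R)-2-methylbutanoyl]oxy}pent-2-enoate | CC1=CC(O)OC12CC[C@](CO)(C[C@@H](OC(=O)[C@H](C)CC)/C=C(\CBr)C(=O)OC)O2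
F4 | step 2 | trimethyl{[(3E)-4-phenylbuta-1,3-dien-2-yl]oxy}silane | C=C(O[Si](C)(C)C)/C=C/c1ccccc1
F5 | step 2 | ethyl (2R,5E)-2-[2-(3-methylfuran-2-yl)ethyl]-4-oxo-6-phenyl-2-[(trimethylsilyl)oxy]hex-5-enoate | Cc1ccoc1CC[C@](C(=O)OCC)(CC(=O)/C=C/c1ccccc1)O[Si](C)(C)C
F6 | step 8 | methyl 2-[bis(2-methylpropyl)alumanyl]prop-2-enoate | C=C(C(=O)OC)[Al](CC(C)C)CC(C)C
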